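The dihydrofuran ring (O1–C2–C3–C3a–C7a) is cut off the phloroglucinol ring at C3–C3a and O1–C7a, so that O1, C2 (R) and C3 come intact from one enantiopure epoxide. The key step, a palladium/norbornene (Catellani-type) annulation, forms both bonds at once: the iodine-bearing carbon of 1-iodo-3,5-bis(methoxymethoxy)benzene becomes C7a and an ortho C–H becomes C3a. It exploits that C3a and C7a are adjacent ring carbons of a 1,3-dioxygenated benzene whose two ortho positions are equivalent, the third phloroglucinol oxygen arriving with the epoxide. Directed metalation then acylates C5, dehydration unveils the isopropenyl group, and a Mannich-type methylene transfer attaches the pyrone at C7.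

Key step: step 3

Assumption: from the SMILES, C2 of the dihydrofuran is R and the acyl group is (R)-2-methylbutanoyl. Atom labels follow benzofuran numbering of the target. Compounds 1, 3, 7, 16 and 17 are taken as commercially available.

Step 1
Reactants: 1 5-iodoresorcinol
Product: 2 1-iodo-3,5-bis(methoxymethoxy)benzene
Conditions: MOMCl (2.6 equiv), i-Pr2NEt (3 equiv), CH2Cl2, 0 °C → rt
Reagents that add atoms: chloromethyl methyl ether, COCCl
Why: Double O-alkylation of the two phenols by the reactive α-chloro ether (Williamson-type acetal formation) should be clean and installs the groups that later direct metalation; no stereocentre is involved.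

Step 2
Reactants: 3 methyl (2R)-oxirane-2-carboxylate (methyl (R)-glycidate)
Product: 5 triethyl({2-[(2R)-oxiran-2-yl]propan-2-yl}oxy)silane, via lithium alkoxide 4 (not isolated)
Conditions: MeLi (2.1 equiv), THF, −78 °C; then Et3SiCl (1.2 equiv), DMAP (cat.), −78 °C → rt; H2O work-up
Reagents that add atoms: methyllithium, [Li]C; chlorotriethylsilane, CC[Si](Cl)(CC)CC
Why: Double 1,2-addition of MeLi to the ester at −78 °C should outrun epoxide opening, and O-silylation of the tertiary lithium alkoxide in the same flask blocks Payne rearrangement; the stereocentre is the glycidate carbon, which is not touched, so R is retained.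

Step 3
Reactants: 2 1-iodo-3,5-bis(methoxymethoxy)benzene; 5 triethyl({2-[(2R)-oxiran-2-yl]propan-2-yl}oxy)silane
Product: 6 (2R)-4,6-bis(methoxymethoxy)-2-{2-[(triethylsilyl)oxy]propan-2-yl}-2,3-dihydro-1-benzofuran
Conditions: Pd(OAc)2 (10 mol %), XPhos (20 mol %), 1-methylbicyclo[2.2.1]hept-2-ene (1.0 equiv), K2CO3 (2.5 equiv), 5 (2 equiv), NMP, 80 °C, Ar
Reagents that add atoms: none
Why: Oxidative addition of zerovalent palladium into the C–I bond, norbornene insertion and ortho C–H palladation give an aryl–norbornyl palladacycle of divalent palladium, which opens epoxide 5 at its terminal CH2 (via tetravalent palladium) and forms the aryl–CH2 bond by reductive elimination; β-carbon elimination then expels norbornene and the tethered alkoxide closes the ring by C(aryl)–O reductive elimination at the former C–I carbon, returning zerovalent palladium. The closest known reaction type is the palladium/norbornene (Catellani-type) annulation of aryl iodides with epoxides to 2,3-dihydrobenzofurans. The dihydrofuran ring closes as a formal (3+2) annulation whose last event is a five-membered-ring C–O reductive elimination from a six-membered aryl palladium alkoxide. No stereocentre is created: C2 is the carbinol carbon of 5, its C–O bond is never broken, and its R configuration is carried over with retention. The step needs attack at the terminal rather than the internal epoxide carbon, secured by the adjacent fully substituted carbon, and a single ortho alkylation, secured because the two ortho C–H bonds of 2 are equivalent, the new substituent is buttressed by the neighbouring methoxymethoxy group and the bridgehead-substituted norbornene favours norbornene extrusion after one alkylation. The triethylsilyl ether keeps the tertiary oxygen out of the C–O coupling and out of Payne rearrangement, and the bulky biaryl phosphine favours C–O reductive elimination over β-hydride loss from the alkoxide.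

Step 4
Reactants: 7 (2R)-2-methylbutanoic acid
Product: 9 (2R)-N-methoxy-N,2-dimethylbutanamide, via acyl imidazole 8 (not isolated)
Conditions: 1,1'-carbonyldiimidazole (1.1 equiv), CH2Cl2, 0 °C → rt; then MeNH(OMe)·HCl (1.2 equiv), rt
Reagents that add atoms: N,O-dimethylhydroxylamine hydrochloride, CNOC.Cl
Why: Amide formation through the acyl imidazole should give the Weinreb amide without epimerisation, since a simple α-alkyl acyl imidazole has no easy racemisation path under these near-neutral conditions; the R centre comes unchanged from the acid.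

Step 5
Reactants: 6 (2R)-4,6-bis(methoxymethoxy)-2-{2-[(triethylsilyl)oxy]propan-2-yl}-2,3-dihydro-1-benzofuran; 9 (2R)-N-methoxy-N,2-dimethylbutanamide
Product: 11 (2R)-1-[(2R)-4,6-bis(methoxymethoxy)-2-{2-[(triethylsilyl)oxy]propan-2-yl}-2,3-dihydro-1-benzofuran-5-yl]-2-methylbutan-1-one, via C5 aryllithium 10 (not isolated)
Conditions: n-BuLi (1.05 equiv), THF, 0 °C, 1 h; then 9 (1.3 equiv), −78 °C → rt; H2O
Reagents that add atoms: none
Why: Directed ortho-metalation at C5, the only ring C–H flanked by two methoxymethoxy groups, followed by Weinreb ketone synthesis should give the ketone, the chelated tetrahedral adduct preventing over-addition and enolisation so that the R centre of 9 is carried over and C2 is untouched.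

Step 6
Reactants: 11 (2R)-1-[(2R)-4,6-bis(methoxymethoxy)-2-{2-[(triethylsilyl)oxy]propan-2-yl}-2,3-dihydro-1-benzofuran-5-yl]-2-methylbutan-1-one
Product: 12 (2R)-1-[(2R)-2-(2-hydroxypropan-2-yl)-4,6-bis(methoxymethoxy)-2,3-dihydro-1-benzofuran-5-yl]-2-methylbutan-1-one
Conditions: Bu4NF (1.5 equiv), AcOH (1.5 equiv), THF, rt
Reagents that add atoms: none
Why: Fluoride-induced desilylation, buffered with acetic acid to keep the ketone α-centre from enolising, should free the tertiary alcohol while the methoxymethyl ethers and both stereocentres stay untouched.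

Step 7
Reactants: 12 (2R)-1-[(2R)-2-(2-hydroxypropan-2-yl)-4,6-bis(methoxymethoxy)-2,3-dihydro-1-benzofuran-5-yl]-2-methylbutan-1-one
Product: 14 (2R)-1-[(2R)-4,6-bis(methoxymethoxy)-2-(prop-1-en-2-yl)-2,3-dihydro-1-benzofuran-5-yl]-2-methylbutan-1-one, via sulfamate ester 13 (not isolated)
Conditions: Burgess reagent (methyl N-(triethylammoniosulfonyl)carbamate, 2 equiv), toluene, rt → 70 °C
Reagents that add atoms: none
Why: Burgess dehydration through the sulfamate ester (syn elimination) should take one of the six methyl hydrogens rather than the hindered C2–H on the oxygen-bearing ring carbon, giving the isopropenyl group under non-acidic conditions without touching C2.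

Step 8
Reactants: 14 (2R)-1-[(2R)-4,6-bis(methoxymethoxy)-2-(prop-1-en-2-yl)-2,3-dihydro-1-benzofuran-5-yl]-2-methylbutan-1-one
Product: 15 (2R)-1-[(2R)-4,6-dihydroxy-2-(prop-1-en-2-yl)-2,3-dihydro-1-benzofuran-5-yl]-2-methylbutan-1-one
Conditions: HCl (1.25 M in MeOH), 0 °C → rt
Reagents that add atoms: none
Why: Acid-catalysed acetal exchange with methanol should remove both methoxymethyl ethers, which are activated by the flanking carbonyl, under conditions mild enough to spare the 1,1-disubstituted alkene, the allylic aryl ether and both stereocentres.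

Step 9
Reactants: 16 methyl 3-oxopentanoate; 17 N-methoxy-N-methylpropanamide
Product: 19 methyl 4-methyl-3,5-dioxoheptanoate, via dilithium dianion 18 (not isolated)
Conditions: 16 (2 equiv), LiN(i-Pr)2 (4.1 equiv), THF, −78 → 0 °C; then 17 (1 equiv), −78 → 0 °C; 1 M HCl
Reagents that add atoms: none
Why: Claisen-type C-acylation of the β-keto ester 2,4-dianion at its more nucleophilic γ-carbon by the Weinreb amide should give the 3,5-diketo ester; the new methine centre forms as a mixture and becomes sp2 in the next step.

Step 10
Reactants: 19 methyl 4-methyl-3,5-dioxoheptanoate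
Product: 20 6-ethyl-4-hydroxy-5-methyl-2H-pyran-2-one
Conditions: DBU (1.2 equiv), toluene, 110 °C; then 1 M HCl
Reagents that add atoms: none
Why: Base-mediated enol lactonisation (attack of the C5 enolate oxygen on the ester with loss of methanol) and tautomerisation should give the 4-hydroxy-2-pyrone; no stereocentre remains.

Step 11
Reactants: 15 (2R)-1-[(2R)-4,6-dihydroxy-2-(prop-1-en-2-yl)-2,3-dihydro-1-benzofuran-5-yl]-2-methylbutan-1-one; 20 6-ethyl-4-hydroxy-5-methyl-2H-pyran-2-one
Product: 23 6-ethyl-4-hydroxy-3-({(2R)-4,6-dihydroxy-5-[(2R)-2-methylbutanoyl]-2-(prop-1-en-2-yl)-2,3-dihydro-1-benzofuran-7-yl}methyl)-5-methyl-2H-pyran-2-one, via Mannich base 21 (not isolated), via methylidene pyrandione 22 (not isolated)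
Conditions: 20, CH2=NMe2+ I− (1.0 equiv), MeCN, rt; then 15 (1.0 equiv), 60 °C
Reagents that add atoms: N,N-dimethylmethylideneammonium iodide (Eschenmoser's salt), C=[N+](C)C.[I-]
Why: Mannich aminomethylation of the pyrone at C3, thermal loss of dimethylamine to the methylidene dione and Michael-type Friedel–Crafts capture by C7 of 15, the only free nucleophilic ring position, should give the methylene-bridged target without forming or touching a stereocentre.

Compound list

1 | 5-iodoresorcinol (5-iodobenzene-1,3-diol) | Oc1cc(O)cc(I)c1 | starting material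
2 | 1-iodo-3,5-bis(methoxymethoxy)benzene | COCOc1cc(OCOC)cc(I)c1 | intermediate
3 | methyl (2R)-oxirane-2-carboxylate | COC(=O)[C@H]1CO1 | starting material
4 | lithium 2-[(2R)-oxiran-2-yl]propan-2-olate (formed in the flask, not isolated) | [Li+].CC(C)([O-])[C@H]1CO1 | intermediate
5 | triethyl({2-[(2R)-oxiran-2-yl]propan-2-yl}oxy)silane | CC[Si](CC)(CC)OC(C)(C)[C@H]1CO1 | intermediate
6 | (2R)-4,6-bis(methoxymethoxy)-2-{2-[(triethylsilyl)oxy]propan-2-yl}-2,3-dihydro-1-benzofuran | CC[Si](CC)(CC)OC(C)(C)[C@H]1Cc2c(OCOC)cc(OCOC)cc2O1 | intermediate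
7 | (2R)-2-methylbutanoic acid | CC[C@@H](C)C(=O)O | starting material
8 | (2R)-1-(1H-imidazol-1-yl)-2-methylbutan-1-one (formed in the flask, not isolated) | CC[C@@H](C)C(=O)n1ccnc1 | intermediate
9 | (2R)-N-methoxy-N,2-dimethylbutanamide | CC[C@@H](C)C(=O)N(C)OC | intermediate
10 | C5 aryllithium of 6, [(2R)-4,6-bis(methoxymethoxy)-2-{2-[(triethylsilyl)oxy]propan-2-yl}-2,3-dihydro-1-benzofuran-5-yl]lithium (formed in the flask, not isolated) | CC[Si](CC)(CC)OC(C)(C)[C@H]1Cc2c(OCOC)c([Li])c(OCOC)cc2O1 | intermediate
11 | (2R)-1-[(2R)-4,6-bis(methoxymethoxy)-2-{2-[(triethylsilyl)oxy]propan-2-yl}-2,3-dihydro-1-benzofuran-5-yl]-2-methylbutan-1-one | CC[Si](CC)(CC)OC(C)(C)[C@H]1Cc2c(OCOC)c(C(=O)[C@H](C)CC)c(OCOC)cc2O1 | intermediate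
12 | (2R)-1-[(2R)-2-(2-hydroxypropan-2-yl)-4,6-bis(methoxymethoxy)-2,3-dihydro-1-benzofuran-5-yl]-2-methylbutan-1-one | CC(C)(O)[C@H]1Cc2c(OCOC)c(C(=O)[C@H](C)CC)c(OCOC)cc2O1 | intermediate
13 | triethylammonium salt of the N-(methoxycarbonyl)sulfamate ester of alcohol 12 (formed in the flask, not isolated) | CC[NH+](CC)CC.COC(=O)[N-]S(=O)(=O)OC(C)(C)[C@H]1Cc2c(OCOC)c(C(=O)[C@H](C)CC)c(OCOC)cc2O1 | intermediate
14 | (2R)-1-[(2R)-4,6-bis(methoxymethoxy)-2-(prop-1-en-2-yl)-2,3-dihydro-1-benzofuran-5-yl]-2-methylbutan-1-one | C=C(C)[C@H]1Cc2c(OCOC)c(C(=O)[C@H](C)CC)c(OCOC)cc2O1 | intermediate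
15 | (2R)-1-[(2R)-4,6-dihydroxy-2-(prop-1-en-2-yl)-2,3-dihydro-1-benzofuran-5-yl]-2-methylbutan-1-one | C=C(C)[C@H]1Cc2c(O)c(C(=O)[C@H](C)CC)c(O)cc2O1 | intermediate
16 | methyl 3-oxopentanoate | CCC(=O)CC(=O)OC | starting material
17 | N-methoxy-N-methylpropanamide | CCC(=O)N(C)OC | starting material
18 | dilithium 2,4-dianion of methyl 3-oxopentanoate (formed in the flask, not isolated) | [Li+].[Li+].C[CH-]C(=O)[CH-]C(=O)OC | intermediate
19 | methyl 4-methyl-3,5-dioxoheptanoate (C4 unassigned, keto-enol mixture) | CCC(=O)C(C)C(=O)CC(=O)OC | intermediate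
20 | 6-ethyl-4-hydroxy-5-methyl-2H-pyran-2-one | CCc1oc(=O)cc(O)c1C | intermediate
21 | 3-[(dimethylamino)methyl]-6-ethyl-4-hydroxy-5-methyl-2H-pyran-2-one hydroiodide (formed in the flask, not isolated) | CCc1oc(=O)c(C[NH+](C)C)c(O)c1C.[I-] | intermediate
22 | 6-ethyl-5-methyl-3-methylidene-2H-pyran-2,4(3H)-dione (formed in the flask, not isolated) | CCC1=C(C)C(=O)C(=C)C(=O)O1 | intermediate
23 | 6-ethyl-4-hydroxy-3-({(2R)-4,6-dihydroxy-5-[(2R)-2-methylbutanoyl]-2-(prop-1-en-2-yl)-2,3-dihydro-1-benzofuran-7-yl}methyl)-5-methyl-2H-pyran-2-one | C=C(C)[C@H]1Cc2c(O)c(C(=O)[C@H](C)CC)c(O)c(Cc3c(O)c(C)c(CC)oc3=O)c2O1 | target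

Total step count: 11. Longest linear sequence: 7 steps (steps 1, 3, 5, 6, 7, 8, 11; the branch through step 2 is equally long).

Steps most likely to fail

Step 3. The remaining ortho C–H (later C7) may be alkylated a second time before norbornene is expelled. The palladium-bound alkoxide may also lose a β-hydride instead of forming the C–O bond, or palladation next to the methoxymethoxy group may be slow. The fallback sets out from 2 and 5 and comes back at 6, building the same ring in separate known steps. Iodination of 2 with N-iodosuccinimide (MeCN, 0 °C), ortho to the iodine and para to a methoxymethoxy group, should give 1,2-diiodo-3,5-bis(methoxymethoxy)benzene F1. Iodine–magnesium exchange with i-PrMgCl·LiCl at −40 °C should take the iodine flanked by the chelating methoxymethoxy group. CuI-catalysed opening of 5 at its terminal carbon should then give (2R)-1-[2-iodo-4,6-bis(methoxymethoxy)phenyl]-3-methyl-3-[(triethylsilyl)oxy]butan-2-ol F2. Intramolecular Ullmann etherification (CuI, 1,10-phenanthroline, Cs2CO3, toluene, 110 °C) should close the ring to 6 with the carbinol configuration untouched.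

Step 5. Lithiation may compete at C7, between the ring oxygen and a methoxymethoxy group, and the hindered aryllithium may abstract the α-proton of 9 instead of adding to it. The fallback sets out from 2 and comes back at 11 by acylating before the ring is built. Deprotonation of 2 with lithium 2,2,6,6-tetramethylpiperidide (THF, −78 °C) should occur at the only position flanked by two methoxymethoxy groups, and an amide base leaves the iodide alone. Addition of 9 should give (2R)-1-[4-iodo-2,6-bis(methoxymethoxy)phenyl]-2-methylbutan-1-one F3. Annulation of F3 with 5 under the conditions of step 3 should then give 11 directly.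

Step 11. The methylidene dione 22 may be captured by a second molecule of pyrone 20, giving the methylene-bis-pyrone, faster than by 15. The fallback sets out from 15 and comes back at 23 by reversing the roles of the two partners. Mannich reaction of 15 with CH2=NMe2+ I− and Et3N (CH2Cl2, rt) at C7 should give (2R)-1-[(2R)-7-[(dimethylamino)methyl]-4,6-dihydroxy-2-(prop-1-en-2-yl)-2,3-dihydro-1-benzofuran-5-yl]-2-methylbutan-1-one F4. Heating F4 with 20 in dioxane at 90 °C should release dimethylamine and form the ortho-quinone methide on the benzofuran side, which only the pyrone can trap, giving 23.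

Further compounds

F1 | step 3 | 1,2-diiodo-3,5-bis(methoxymethoxy)benzene | COCOc1cc(OCOC)c(I)c(I)c1
F2 | step 3 | (2R)-1-[2-iodo-4,6-bis(methoxymethoxy)phenyl]-3-methyl-3-[(triethylsilyl)oxy]butan-2-ol | CC[Si](CC)(CC)OC(C)(C)[C@H](O)Cc1c(I)cc(OCOC)cc1OCOC
F3 | step 5 | (2R)-1-[4-iodo-2,6-bis(methoxymethoxy)phenyl]-2-methylbutan-1-one | CC[C@@H](C)C(=O)c1c(OCOC)cc(I)cc1OCOC
F4 | step 11 | (2R)-1-[(2R)-7-[(dimethylamino)methyl]-4,6-dihydroxy-2-(prop-1-en-2-yl)-2,3-dihydro-1-benzofuran-5-yl]-2-methylbutan-1-one | C=C(C)[C@H]1Cc2c(O)c(C(=O)[C@H](C)CC)c(O)c(CN(C)C)c2O1
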